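How much target can the flask hold within 25 h, and at what time?

1. time, not beyond 25 h, at which the flask holds most target
2. the amount of target, in percent of the starting material charged, at that time

| setting | birch | elm | flask |
|---|---|---|---|
| starting material | 0.10 M | 0.10 M | 0.10 M |
| second substrate | 1.4 equiv | 2.2 equiv | 1.00 equiv |
| coupling partner | 0.95 equiv | 0.95 equiv | 0.950 equiv |
| free catalyst | 0.63 mol% | 0.63 mol% | 0.63 mol% |
| remark | run made earlier | run made earlier |  |
| time |  |  | 25 h |

- birch (time / h: target / %): 1.50: 14.0; 3.00: 18.1; 6.00: 19.1; 15.0: 17.4; 30.0: 13.0
- elm (time / h: target / %): 1.50: 9.1; 3.00: 14.3; 6.00: 13.5; 15.0: 14.9; 30.0: 11.2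

(standard deviation of a reading: 1 percentage point)



The birch and elm runs differ in second substrate. The elm run, with more of it, has a lower highest reading than the birch run: 14.9% against 19.1%. This suggests that second substrate competes with starting material for the coupling partner.

The symmetric case gives a scale. Suppose the coupling partner divides between the two in proportion to their charges, without preference. The target, as a fraction of the starting material charged, then equals the statistical share: equivalents of coupling partner divided by one plus the equivalents of second substrate. That share is 39.6% for the birch run and 29.7% for the elm run.

The realised fraction is the highest reading divided by the statistical share, and one would be the symmetric case itself. Averaged over the two runs, it reads 0.492, about half, with the scatter of the readings in it.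

The flask has a statistical share of 47.5%, so this reckoning expects 23.4%. For the time it takes the birch run, the nearest recipe, whose highest reading stands at 6.00 h.

The forecast gives 24% at 4 h, close to this reckoning in amount but earlier than the time taken from the birch run. Its ground for the time: “The rise also appears faster with less substrate”.

The flask reaches 24.9% at 6.01 h.

    starting material + free catalyst ⇌ catalyst intermediate A (K = 10.0 L mol⁻¹, k = 0.298 L mol⁻¹ s⁻¹)
    coupling partner + catalyst intermediate B → free catalyst + second product (k = 0.245 L mol⁻¹ s⁻¹)
    second substrate + free catalyst ⇌ catalyst intermediate B (K = 70.8 L mol⁻¹, k = 0.270 L mol⁻¹ s⁻¹)
    target + free catalyst ⇌ isomer of the product + free catalyst, rate k4*[free catalyst]*[target] forward; the back reaction follows from the equilibrium constant (K = 12.3, k = 0.0700 L mol⁻¹ s⁻¹)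
    coupling partner + catalyst intermediate A → free catalyst + target (k = 0.303 L mol⁻¹ s⁻¹)

Up to 6.01 h, coupling partner falls to 9.36% of its charge, reacting with catalyst intermediate A to target and with catalyst intermediate B to second product, while 5.68% isomer of the product forms. Coupling partner, the limiting reagent, stands at 0.540% by 12.5 h, and by 25.0 h target is down to 14.0% with isomer of the product at 18.9%. The flask's realised fraction is 0.524, beside the 0.492 read from the runs. For the neighbour charged with 0.250 equiv of second substrate, the statistical share is 76.0%, so the fraction 0.492 expects 37.4%, and that neighbour reached 37.6%.

The readings are simulated with constants of no real substance; noise was put on by code.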